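Ring D of the naphthol half is cut at C2'–C3' and C4'–C4a'. In one operation, an α-keto radical at C2' of a ring C aryl ketone (C1' carbonyl) adds to the methyl-bearing carbon of 1-methoxyprop-1-yne, and the resulting methoxyvinyl radical closes onto C4a', the only free ortho carbon of ring C. The step exploits the 1,4-dioxygenated ring D: it delivers the C1' hydroxyl and the C4' methyl ether already differentiated, with the C3' methyl and the C2' biaryl carbon in place. Its precursor is a racemic α-bromo deoxybenzoin whose α-aryl group is the benzyl-protected naphthohydroquinone of rings A and B.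

Key step: step 9

Remarks on the chemistry:
- Rings A/B are the quinone half (C1–C8a); rings C/D are the naphthol half (ring D carries C1'–C4').
- The biaryl axis C2–C2' is not a defined stereoelement of the target. The only stereocentre of the route (C2' of 13) is racemic and becomes sp2 in step 9, so no stereocontrol is needed.
- 2,5-Dibromobenzoquinone (not the 2,6-isomer) is the dienophile that leaves bromine at C2, next to the carbonyl remote from the C5 oxygen.
- Benzyl is kept as the only protecting group: it survives enolate, palladium and radical chemistry, and all three ethers fall in one neutral operation.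

Step 1
Reactants: 1 methyl 3-methylbut-2-enoate
Product: 2 1-methoxy-3-methyl-1-[(trimethylsilyl)oxy]buta-1,3-diene
Conditions: LDA, THF, −78 °C; TMSCl, −78 °C to rt; distil
Reagents that add atoms: chlorotrimethylsilane, C[Si](C)(C)Cl
Why: Kinetic γ-deprotonation of the ester by LDA and O-silylation of the dienolate (silyl ketene acetal formation) give the 1-oxygenated diene; no stereocentre is formed.

Step 2
Reactants: 2 1-methoxy-3-methyl-1-[(trimethylsilyl)oxy]buta-1,3-diene; 3 2,5-dibromocyclohexa-2,5-diene-1,4-dione
Product: 5 2-bromo-5-hydroxy-7-methylnaphthalene-1,4-dione, via bromo ketal cycloadduct 4 (not isolated)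
Conditions: CH2Cl2, −30 °C to rt; then SiO2, rt
Reagents that add atoms: none
Why: Regioselective Diels–Alder cycloaddition of a vinylketene acetal to a bromoquinone: the nucleophilic diene terminus bonds to the unbrominated carbon of one bromoalkene, so that after loss of HBr and methanol and desilylation the new hydroxyl (C5) lies peri to C4=O and the untouched bromine sits at C2, next to C1=O.

Step 3
Reactants: 5 2-bromo-5-hydroxy-7-methylnaphthalene-1,4-dione
Product: 6 2-bromo-5-methoxy-7-methylnaphthalene-1,4-dione
Conditions: MeI, Ag2O, CH2Cl2, rt, dark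
Reagents that add atoms: iodomethane, CI
Why: Ag2O-promoted O-methylation (Williamson type) alkylates the chelated peri hydroxyl under non-basic conditions that the bromoquinone tolerates.

Step 4
Reactants: 6 2-bromo-5-methoxy-7-methylnaphthalene-1,4-dione
Product: 8 1,4-bis(benzyloxy)-2-bromo-5-methoxy-7-methylnaphthalene, via 2-bromo-5-methoxy-7-methylnaphthalene-1,4-diol 7 (not isolated)
Conditions: Na2S2O4, Bu4NBr, THF/H2O, rt; then KOH, BnBr (excess), rt, argon
Reagents that add atoms: benzyl bromide, BrCc1ccccc1
Why: Reductive alkylation: dithionite reduces the quinone to the naphthalene-1,4-diol, whose phenoxides undergo Williamson benzylation under phase transfer before air can re-oxidise them.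

Step 5
Reactants: 9 1-(2,3-dihydroxyphenyl)ethan-1-one
Product: 11 1-[3-(benzyloxy)-2-methoxyphenyl]ethan-1-one, via sodium 2-acetyl-6-(benzyloxy)phenolate 10 (not isolated)
Conditions: NaH (2.05 equiv), DMSO, rt; BnBr (1.0 equiv), rt; then MeI, rt to 40 °C
Reagents that add atoms: benzyl bromide, BrCc1ccccc1; iodomethane, CI
Why: Sequential Williamson etherification of the catecholate dianion: the 3-oxide, neither conjugated with nor chelated by the acetyl group, is the more nucleophilic oxygen and takes the benzyl group, and the remaining chelated 2-phenoxide is then methylated in the same flask.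

Step 6
Reactants: 11 1-[3-(benzyloxy)-2-methoxyphenyl]ethan-1-one; 8 1,4-bis(benzyloxy)-2-bromo-5-methoxy-7-methylnaphthalene
Product: 12 1-[3-(benzyloxy)-2-methoxyphenyl]-2-[1,4-bis(benzyloxy)-5-methoxy-7-methylnaphthalen-2-yl]ethan-1-one
Conditions: Pd(OAc)2 (5 mol%), XPhos (2-dicyclohexylphosphino-2',4',6'-triisopropylbiphenyl, 10 mol%), NaOtBu (2.2 equiv), toluene, 80 °C
Reagents that add atoms: none
Why: Palladium-catalysed α-arylation of a ketone enolate (oxidative addition of 8 to zerovalent palladium, enolate binding, reductive elimination); the bulky dialkylbiarylphosphine copes with the ortho benzyloxy group, and the more hindered, more acidic product resists a second arylation.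

Step 7
Reactants: 12 1-[3-(benzyloxy)-2-methoxyphenyl]-2-[1,4-bis(benzyloxy)-5-methoxy-7-methylnaphthalen-2-yl]ethan-1-one
Product: 13 1-[3-(benzyloxy)-2-methoxyphenyl]-2-[1,4-bis(benzyloxy)-5-methoxy-7-methylnaphthalen-2-yl]-2-bromoethan-1-one (racemic)
Conditions: LiHMDS, THF, −78 °C; enolate added to NBS, THF, −78 °C
Reagents that add atoms: N-bromosuccinimide, O=C1CCC(=O)N1Br
Why: Electrophilic bromination of a preformed lithium enolate: the doubly activated benzylic α-proton is removed completely, and the enolate takes bromine from NBS at −78 °C far faster than the electron-rich arenes; the new stereocentre is racemic and is erased in step 9.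

Step 8
Reactants: 14 2-chloro-1,1-dimethoxyethane
Product: 16 1-methoxyprop-1-yne, via sodium methoxyethynide 15 (not isolated)
Conditions: NaNH2 (3.1 equiv), liquid NH3, −33 °C; then MeI, −70 to −33 °C; distil, store cold over K2CO3
Reagents that add atoms: iodomethane, CI
Why: Base-induced double elimination (methanol, then HCl) of the chloroacetal gives methoxyacetylene, which is deprotonated in the flask, and SN2 methylation of the acetylide gives the ynol ether (the established route to 1-alkoxy-1-alkynes).

Step 9
Reactants: 13 1-[3-(benzyloxy)-2-methoxyphenyl]-2-[1,4-bis(benzyloxy)-5-methoxy-7-methylnaphthalen-2-yl]-2-bromoethan-1-one; 16 1-methoxyprop-1-yne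
Product: 18 7-(benzyloxy)-2-[1,4-bis(benzyloxy)-5-methoxy-7-methylnaphthalen-2-yl]-4,8-dimethoxy-3-methylnaphthalen-1-ol, via 2H-naphthalen-1-one tautomer 17 (not isolated)
Conditions: Ir(ppy)3 [tris(2-phenylpyridinato)iridium] (2 mol%), 16 (5 equiv), 2,6-lutidine (2 equiv), degassed MeCN/CH2Cl2, 450 nm LEDs, rt
Reagents that add atoms: none
Why: Proposed new method: excited Ir(ppy)3 transfers one electron to the C–Br bond of 13, and the electrophilic α-keto radical at C2' adds to the methyl-bearing carbon of the ynol ether (the electron-rich carbon remote from oxygen), which forms C2'–C3' and leaves an α-methoxyvinyl radical at C4'. This σ-radical attacks C4a' of ring C, closing the six-membered ring D through C4'–C4a' by ortho attack (homolytic aromatic substitution, formally 6-exo-trig with respect to the C4a'=C5' bond); the cyclohexadienyl radical is oxidised by tetravalent iridium (or passes its electron to a further molecule of 13 in a chain), and proton loss gives dienone 17, which enolises to naphthol 18. The closest known reaction types are the photoredox annulation of 2-bromo-1,3-dicarbonyl compounds with alkynes and the Mn(OAc)3-mediated annulation of β-keto esters with alkynes, both leading to 1-naphthols; neither has been shown with an ynol ether or with an α-aryl α-bromo ketone. No stereocentre is created: the racemic centre of 13 becomes sp2 and the biaryl axis is not resolved. Two selectivities are needed: the site of addition on the alkyne follows from the polarisation of the ynol ether matched with an electrophilic radical, and the site of ring closure follows from C4a' (para to the C7' benzyloxy group) being the only unsubstituted ortho carbon, the other being blocked by the C8' methoxy group, while closure onto the naphthyl ring would need a strained five-membered transition state. Lutidine takes up HBr, so the acid-labile ynol ether and the enol ether of 17 survive, and the C4' oxygen arrives as a methyl ether while C1' emerges as the free hydroxyl.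

Step 10
Reactants: 18 7-(benzyloxy)-2-[1,4-bis(benzyloxy)-5-methoxy-7-methylnaphthalen-2-yl]-4,8-dimethoxy-3-methylnaphthalen-1-ol
Product: 20 Burmanin C, via biaryl tetrol 19 (not isolated)
Conditions: H2 (1 atm), 10% Pd/C, EtOAc/MeOH, rt; filter; then air, rt
Reagents that add atoms: none
Why: Heterogeneous hydrogenolysis cleaves the three benzyl aryl ethers, and the liberated naphthalene-1,4-diol of rings A/B is autoxidised by air to the quinone, whereas ring D, whose para oxygen is a methyl ether, cannot form a quinone and stays as the naphthol.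

Compound list
1 | methyl 3-methylbut-2-enoate | CC(C)=CC(=O)OC | starting material
2 | 1-methoxy-3-methyl-1-[(trimethylsilyl)oxy]buta-1,3-diene (E/Z mixture at C1) | COC(O[Si](C)(C)C)=CC(C)=C | intermediate
3 | 2,5-dibromocyclohexa-2,5-diene-1,4-dione | O=C1C=C(Br)C(=O)C=C1Br | starting material
4 | 2,4a-dibromo-5-methoxy-7-methyl-5-[(trimethylsilyl)oxy]-4a,5,8,8a-tetrahydronaphthalene-1,4-dione (racemic, cis-fused, C5 not controlled; not isolated) | COC1(O[Si](C)(C)C)C=C(C)CC2C(=O)C(Br)=CC(=O)C12Br | intermediate
5 | 2-bromo-5-hydroxy-7-methylnaphthalene-1,4-dione | O=C1C=C(Br)C(=O)c2cc(C)cc(O)c12 | intermediate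
6 | 2-bromo-5-methoxy-7-methylnaphthalene-1,4-dione | COc1cc(C)cc2C(=O)C(Br)=CC(=O)c12 | intermediate
7 | 2-bromo-5-methoxy-7-methylnaphthalene-1,4-diol (not isolated) | COc1cc(C)cc2c(O)c(Br)cc(O)c12 | intermediate
8 | 1,4-bis(benzyloxy)-2-bromo-5-methoxy-7-methylnaphthalene | COc1cc(C)cc2c(OCc3ccccc3)c(Br)cc(OCc3ccccc3)c12 | intermediate
9 | 1-(2,3-dihydroxyphenyl)ethan-1-one | CC(=O)c1cccc(O)c1O | starting material
10 | sodium 2-acetyl-6-(benzyloxy)phenolate (not isolated) | CC(=O)c1cccc(OCc2ccccc2)c1[O-].[Na+] | intermediate
11 | 1-[3-(benzyloxy)-2-methoxyphenyl]ethan-1-one | COc1c(OCc2ccccc2)cccc1C(C)=O | intermediate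
12 | 1-[3-(benzyloxy)-2-methoxyphenyl]-2-[1,4-bis(benzyloxy)-5-methoxy-7-methylnaphthalen-2-yl]ethan-1-one | COc1c(OCc2ccccc2)cccc1C(=O)Cc1cc(OCc2ccccc2)c2c(OC)cc(C)cc2c1OCc1ccccc1 | intermediate
13 | 1-[3-(benzyloxy)-2-methoxyphenyl]-2-[1,4-bis(benzyloxy)-5-methoxy-7-methylnaphthalen-2-yl]-2-bromoethan-1-one (racemic) | COc1c(OCc2ccccc2)cccc1C(=O)C(Br)c1cc(OCc2ccccc2)c2c(OC)cc(C)cc2c1OCc1ccccc1 | intermediate
14 | 2-chloro-1,1-dimethoxyethane | COC(CCl)OC | starting material
15 | sodium methoxyethynide (not isolated) | [Na+].[C-]#COC | intermediate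
16 | 1-methoxyprop-1-yne | CC#COC | intermediate
17 | 7-(benzyloxy)-2-[1,4-bis(benzyloxy)-5-methoxy-7-methylnaphthalen-2-yl]-4,8-dimethoxy-3-methylnaphthalen-1(2H)-one (racemic; not isolated) | COC1=C(C)C(c2cc(OCc3ccccc3)c3c(OC)cc(C)cc3c2OCc2ccccc2)C(=O)c2c(OC)c(OCc3ccccc3)ccc12 | intermediate
18 | 7-(benzyloxy)-2-[1,4-bis(benzyloxy)-5-methoxy-7-methylnaphthalen-2-yl]-4,8-dimethoxy-3-methylnaphthalen-1-ol | COc1c(C)c(-c2cc(OCc3ccccc3)c3c(OC)cc(C)cc3c2OCc2ccccc2)c(O)c2c(OC)c(OCc3ccccc3)ccc12 | intermediate
19 | 2-(1,7-dihydroxy-4,8-dimethoxy-3-methylnaphthalen-2-yl)-5-methoxy-7-methylnaphthalene-1,4-diol (not isolated) | COc1cc(C)cc2c(O)c(-c3c(C)c(OC)c4ccc(O)c(OC)c4c3O)cc(O)c12 | intermediate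
20 | Burmanin C, 2-(1,7-dihydroxy-4,8-dimethoxy-3-methylnaphthalen-2-yl)-5-methoxy-7-methylnaphthalene-1,4-dione | COc1cc(C)cc2c1C(=O)C=C(c1c(C)c(OC)c3ccc(O)c(OC)c3c1O)C2=O | target

Total step count: 10. Longest linear sequence: 8 steps (1, 2, 3, 4, 6, 7, 9, 10, from methyl 3-methylbut-2-enoate).

Steps most likely to fail

Step 9 (the step that carries the new method). The hindered, benzylically stabilised C2' radical may add too slowly to the ynol ether. Reduction or dimerisation of the radical, ipso attack on ring C with aryl migration, or acid-induced loss of the ynol ether would then take over.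

The fallback uses known chemistry: ring D is built as a quinone by a Dötz benzannulation and the biaryl bond by Suzuki–Miyaura coupling. It sets out from bromide 8 and comes back at 18.
- Commercial 3-bromo-2-methoxyphenol is benzylated (BnBr, K2CO3, DMF) to 1-(benzyloxy)-3-bromo-2-methoxybenzene F1.
- Bromine–lithium exchange (n-BuLi, THF, −78 °C), addition to Cr(CO)6 and O-methylation (Me3OBF4) give pentacarbonyl{[3-(benzyloxy)-2-methoxyphenyl](methoxy)methylidene}chromium F2.
- Heating F2 with propyne (THF, 50 °C) and oxidative work-up with (NH4)2Ce(NO3)6 should give 6-(benzyloxy)-5-methoxy-2-methylnaphthalene-1,4-dione F3. The ring closes on the only free ortho carbon, and the methyl group ends next to the carbonyl derived from CO.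
- Br2, then NaOAc in AcOH, gives 6-(benzyloxy)-3-bromo-5-methoxy-2-methylnaphthalene-1,4-dione F4.
- Bromide 8 is borylated (bis(pinacolato)diboron, PdCl2(dppf), KOAc, dioxane, 80 °C) to 2-[1,4-bis(benzyloxy)-5-methoxy-7-methylnaphthalen-2-yl]-4,4,5,5-tetramethyl-1,3,2-dioxaborolane F5.
- Coupling of F4 with F5 (Pd(PPh3)4, K2CO3, dioxane/H2O, 80 °C) gives 6-(benzyloxy)-3-[1,4-bis(benzyloxy)-5-methoxy-7-methylnaphthalen-2-yl]-5-methoxy-2-methylnaphthalene-1,4-dione F6.
- Reduction with Na2S2O4 gives 6-(benzyloxy)-3-[1,4-bis(benzyloxy)-5-methoxy-7-methylnaphthalen-2-yl]-5-methoxy-2-methylnaphthalene-1,4-diol F7. Methylation with one equivalent of MeI (K2CO3, acetone, argon) should take place at the hydroxyl next to the methyl group, because the other hydroxyl is screened by the biaryl substituent and hydrogen-bonded to the peri methoxy group; this gives 18.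

This fallback pays with the selective methylation that the main route avoids.

Step 6. Oxidative addition and reductive elimination at the electron-rich bromide with its ortho benzyloxy group may be slow, so that aldol self-condensation of 11 or a second arylation competes.

The fallback reverses the polarity of the coupling. It sets out from 8 and 11 and comes back at 12.
- Bromide 8 is converted (n-BuLi, THF, −78 °C; B(OiPr)3; dilute HCl) into [1,4-bis(benzyloxy)-5-methoxy-7-methylnaphthalen-2-yl]boronic acid F8.
- Ketone 11 is brominated at the methyl group (PhNMe3Br3, THF, 0 °C) to 1-[3-(benzyloxy)-2-methoxyphenyl]-2-bromoethan-1-one F9.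
- A Suzuki–Miyaura coupling of the α-bromo ketone with the arylboronic acid (Pd2(dba)3, tri(1-naphthyl)phosphine, K3PO4, THF/H2O, rt to 60 °C) forms the same C2'–aryl bond and should give 12.

Step 7. The enolate may be brominated incompletely or may couple with the product, and NBS may attack the electron-rich naphthalene ring.

The fallback is oxygenation followed by substitution. It sets out from 12 and comes back at 13.
- The potassium enolate of 12 (KHMDS, THF, −78 °C) is hydroxylated with 2-(phenylsulfonyl)-3-phenyloxaziridine to racemic 1-[3-(benzyloxy)-2-methoxyphenyl]-2-[1,4-bis(benzyloxy)-5-methoxy-7-methylnaphthalen-2-yl]-2-hydroxyethan-1-one F10.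
- An Appel reaction (CBr4, PPh3, CH2Cl2, 0 °C) then replaces the hydroxyl by bromide without any source of electrophilic bromine and should give 13.

Further compounds
F1 | step 9 | 1-(benzyloxy)-3-bromo-2-methoxybenzene | COc1c(Br)cccc1OCc1ccccc1
F2 | step 9 | pentacarbonyl{[3-(benzyloxy)-2-methoxyphenyl](methoxy)methylidene}chromium | COC(c1cccc(OCc2ccccc2)c1OC)=[Cr](=C=O)(=C=O)(=C=O)(=C=O)=C=O
F3 | step 9 | 6-(benzyloxy)-5-methoxy-2-methylnaphthalene-1,4-dione | CC1=CC(=O)c2c(OC)c(OCc3ccccc3)ccc2C1=O
F4 | step 9 | 6-(benzyloxy)-3-bromo-5-methoxy-2-methylnaphthalene-1,4-dione | CC1=C(Br)C(=O)c2c(OC)c(OCc3ccccc3)ccc2C1=O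
F5 | step 9 | 2-[1,4-bis(benzyloxy)-5-methoxy-7-methylnaphthalen-2-yl]-4,4,5,5-tetramethyl-1,3,2-dioxaborolane | COc1cc(C)cc2c(OCc3ccccc3)c(B3OC(C)(C)C(C)(C)O3)cc(OCc3ccccc3)c12
F6 | step 9 | 6-(benzyloxy)-3-[1,4-bis(benzyloxy)-5-methoxy-7-methylnaphthalen-2-yl]-5-methoxy-2-methylnaphthalene-1,4-dione | CC1=C(c2cc(OCc3ccccc3)c3c(OC)cc(C)cc3c2OCc2ccccc2)C(=O)c2c(OC)c(OCc3ccccc3)ccc2C1=O
F7 | step 9 | 6-(benzyloxy)-3-[1,4-bis(benzyloxy)-5-methoxy-7-methylnaphthalen-2-yl]-5-methoxy-2-methylnaphthalene-1,4-diol | Cc1c(O)c2ccc(OCc3ccccc3)c(OC)c2c(O)c1-c1cc(OCc2ccccc2)c2c(OC)cc(C)cc2c1OCc1ccccc1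
F8 | step 6 | [1,4-bis(benzyloxy)-5-methoxy-7-methylnaphthalen-2-yl]boronic acid | COc1cc(C)cc2c(OCc3ccccc3)c(B(O)O)cc(OCc3ccccc3)c12
F9 | step 6 | 1-[3-(benzyloxy)-2-methoxyphenyl]-2-bromoethan-1-one | COc1c(OCc2ccccc2)cccc1C(=O)CBr
F10 | step 7 | 1-[3-(benzyloxy)-2-methoxyphenyl]-2-[1,4-bis(benzyloxy)-5-methoxy-7-methylnaphthalen-2-yl]-2-hydroxyethan-1-one (racemic) | COc1c(OCc2ccccc2)cccc1C(=O)C(O)c1cc(OCc2ccccc2)c2c(OC)cc(C)cc2c1OCc1ccccc1
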